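**Retrosynthetic overview**
1. Target ⇒ its 7,4'-di-O-benzyl ether; the last step only unmasks the two phenols of the upper unit.
2. C4(upper)–C8(lower) bond ⇒ (2S)-7,4'-bis(benzyloxy)flavan-4-yl cation (from the 2,4-cis flavan-4-ol) + unprotected (−)-epicatechin, bought with lower rings A, C and B and both lower stereocentres in place.
3. Upper ring C (O1–C2 bond) and C2 ⇒ achiral 2'-hydroxychalcone: a chalcone-isomerase-type 6-endo oxa-Michael closure, kept reversible and drained by an enantioselective transfer hydrogenation in one pot (the chemical counterpart of chalcone isomerase plus flavanone 4-reductase).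
4. Chalcone ⇒ Claisen–Schmidt union of a ring A acetophenone and a ring B benzaldehyde, both commercial benzyl ethers.
5. Ring order: upper rings A and B and the whole lower unit are purchased; upper ring C is the only ring made (step 2), and the two flavan units are joined afterwards (step 3).

Assumption: the SMILES is read as (2S,4S)-7,4'-dihydroxyflavan-(4α→8)-(−)-epicatechin (upper unit 2,4-cis, lower unit 2R,3R), and 1, 2 and 6 are taken as catalogue compounds.

**Step 1**
Reactants: 1 1-[4-(benzyloxy)-2-hydroxyphenyl]ethan-1-one; 2 4-(benzyloxy)benzaldehyde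
Product: 3 (E)-1-[4-(benzyloxy)-2-hydroxyphenyl]-3-[4-(benzyloxy)phenyl]prop-2-en-1-one
Conditions: KOH (50% aq, 8 equiv), EtOH, rt, 36 h; then 1 M HCl to pH 3
Reagents that add atoms: none
Why: Claisen–Schmidt (crossed aldol) condensation of a methyl ketone with a non-enolisable aldehyde, in which E1cB dehydration under equilibrating conditions gives only the E-enone and the ortho-phenolate stays open in strong base, so the chalcone precipitates on acidification.

**Step 2**
Reactants: 3 (E)-1-[4-(benzyloxy)-2-hydroxyphenyl]-3-[4-(benzyloxy)phenyl]prop-2-en-1-one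
Product: 5 (2S,4S)-7-(benzyloxy)-2-[4-(benzyloxy)phenyl]chroman-4-ol, via (2S)-flavanone 4 (not isolated)
Conditions: DBU (4 equiv), MeCN/THF 1:1, 40 °C, 2 h; then RuCl[(S,S)-TsDPEN](p-cymene) (2 mol %), HCO2H (3 equiv, added over 6 h), 40 °C, 24 h; recrystallise
Reagents that add atoms: none
Why: Proposed new method: a dynamic kinetic resolution coupled to ring closure, in which DBU closes the 2'-phenolate of 3 onto the enone (6-endo oxa-Michael, as chalcone isomerase does) and keeps the resulting ketone racemising through E1cB ring-opening back to 3, while the Ru–H formed from RuCl[(S,S)-TsDPEN](p-cymene) and formate reduces only the 2S ketone 4 quickly, because only in that enantiomer does the catalyst-dictated hydride face (giving 4S) coincide with the face anti to the equatorial 2-aryl group, so C2 is fixed as S and the alcohol is 2,4-cis; the electron-rich phenolate of 3 should not accept hydride, and the closest known reactions are the transfer-hydrogenative kinetic resolution of racemic flavanones and the dynamic kinetic resolution of 2-substituted chroman-4-ones that racemise by retro-oxa-Michael elimination.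

**Step 3**
Reactants: 5 (2S,4S)-7-(benzyloxy)-2-[4-(benzyloxy)phenyl]chroman-4-ol; 6 (−)-epicatechin (4 equiv)
Product: 8 (2R,3R)-8-{(2S,4S)-7-(benzyloxy)-2-[4-(benzyloxy)phenyl]chroman-4-yl}-2-(3,4-dihydroxyphenyl)chroman-3,5,7-triol, via flavan-4-yl cation 7 (not isolated)
Conditions: TsOH·H2O (10 mol %), THF/CH2Cl2 1:1, 0 °C → rt, 4 h; Sephadex LH-20, then reversed-phase chromatography
Reagents that add atoms: none
Why: Acid-catalysed SN1 Friedel–Crafts alkylation of the kind that extends proanthocyanidin chains in the plant, in which ionisation of 5 with loss of water gives cation 7 (stabilised by the para 7-benzyloxy group and the ortho ring oxygen), which is captured mainly at C8 of excess 6; the carbinol configuration of 5 is lost and the new C4 centre arises by attack on either face of the flattened cation, whose equatorial 2-aryl group gives little bias, so the 4α (2,4-cis, 4S) product 8 is expected in an amount comparable to its 4β epimer and is separated from it and from minor C6-linked isomers.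

**Step 4**
Reactants: 8 (2R,3R)-8-{(2S,4S)-7-(benzyloxy)-2-[4-(benzyloxy)phenyl]chroman-4-yl}-2-(3,4-dihydroxyphenyl)chroman-3,5,7-triol
Product: 9 (2R,3R)-2-(3,4-dihydroxyphenyl)-8-[(2S,4S)-7-hydroxy-2-(4-hydroxyphenyl)chroman-4-yl]chroman-3,5,7-triol
Conditions: H2 (1 atm), Pd(OH)2/C (20 wt %), THF/MeOH 1:1, rt, 3 h; filter under N2, lyophilise
Reagents that add atoms: none
Why: Hydrogenolysis of the two aryl benzyl ethers under neutral room-temperature conditions, which leave the diarylmethine C4–H, the cyclic benzylic C2–O bonds and all four stereocentres untouched, as in routine debenzylation of protected procyanidins.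

**Compound list**
1 | 1-[4-(benzyloxy)-2-hydroxyphenyl]ethan-1-one | CC(=O)c1ccc(OCc2ccccc2)cc1O | starting material
2 | 4-(benzyloxy)benzaldehyde | O=Cc1ccc(OCc2ccccc2)cc1 | starting material
3 | (E)-1-[4-(benzyloxy)-2-hydroxyphenyl]-3-[4-(benzyloxy)phenyl]prop-2-en-1-one | O=C(/C=C/c1ccc(OCc2ccccc2)cc1)c1ccc(OCc2ccccc2)cc1O | intermediate
4 | (2S)-7-(benzyloxy)-2-[4-(benzyloxy)phenyl]chroman-4-one; forms as the racemate, the 2R half reverting to 3 and closing again | O=C1C[C@@H](c2ccc(OCc3ccccc3)cc2)Oc2cc(OCc3ccccc3)ccc12 | intermediate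
5 | (2S,4S)-7-(benzyloxy)-2-[4-(benzyloxy)phenyl]chroman-4-ol (2,4-cis) | O[C@H]1C[C@@H](c2ccc(OCc3ccccc3)cc2)Oc2cc(OCc3ccccc3)ccc12 | intermediate
6 | (−)-epicatechin, (2R,3R)-2-(3,4-dihydroxyphenyl)chroman-3,5,7-triol | O[C@@H]1Cc2c(O)cc(O)cc2O[C@@H]1c1ccc(O)c(O)c1 | starting material
7 | (2S)-7-(benzyloxy)-2-[4-(benzyloxy)phenyl]chroman-4-ylium (benzylic cation, tosylate ion pair) | [CH+]1C[C@@H](c2ccc(OCc3ccccc3)cc2)Oc2cc(OCc3ccccc3)ccc12 | intermediate
8 | (2R,3R)-8-{(2S,4S)-7-(benzyloxy)-2-[4-(benzyloxy)phenyl]chroman-4-yl}-2-(3,4-dihydroxyphenyl)chroman-3,5,7-triol | O(Cc5ccccc5)c1ccc([C@@H]2C[C@H](c3c(O)cc(O)c4c3O[C@H](c3ccc(O)c(O)c3)[C@H](O)C4)c3ccc(OCc5ccccc5)cc3O2)cc1 | intermediate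
9 | (2R,3R)-2-(3,4-dihydroxyphenyl)-8-[(2S,4S)-7-hydroxy-2-(4-hydroxyphenyl)chroman-4-yl]chroman-3,5,7-triol | Oc1ccc([C@@H]2C[C@H](c3c(O)cc(O)c4c3O[C@H](c3ccc(O)c(O)c3)[C@H](O)C4)c3ccc(O)cc3O2)cc1 | target

**Totals**
Total step count: 4. Longest linear sequence: 4 steps (1 + 2 → 3 → 5 → 8 → 9).

**Steps most likely to fail, with fallbacks**

Step 2. The ketone may racemise too slowly relative to reduction of the mismatched enantiomer, or the Ru–H may reduce the C=C bond of 3, lowering ee and yield. The fallback sets out from 1 and comes back to the route at 5. Condense 1 with N,N-dimethylformamide dimethyl acetal (toluene, 100 °C) to the enaminone (E)-1-[4-(benzyloxy)-2-hydroxyphenyl]-3-(dimethylamino)prop-2-en-1-one F1. Close it with aqueous HCl in CH2Cl2 to 7-(benzyloxy)-4H-chromen-4-one F2. Add 4-(benzyloxy)phenylboronic acid to F2 with Pd(OCOCF3)2 and the t-BuPyOx enantiomer that gives the 2S product (NH4PF6, H2O, ClCH2CH2Cl, 60 °C). This gives 4 as an isolable single enantiomer, and NaBH4 (MeOH/THF, 0 °C) delivers hydride anti to the 2-aryl group to give 5. Ring C then comes from a chromone and C2 from a catalytic asymmetric conjugate arylation instead of from the dynamic resolution.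

Step 3. Facial selectivity at C4 is inherently modest, and C6 alkylation and double alkylation compete, so the isolated yield of the 4α isomer may be low. The fallback sets out from 5 and 6 and comes back at 9; it reverses the order at C4 (aryl first, hydrogen last) so that C2 controls C4. Oxidise 5 with MnO2 (CH2Cl2, rt) to the single-enantiomer ketone 4. Convert 6 with NaH and BnBr (DMF, 0 °C → rt) into (2R,3R)-3,5,7-tris(benzyloxy)-2-[3,4-bis(benzyloxy)phenyl]chroman F3. Brominate it at C8 with NBS (CH2Cl2, −78 °C) to give (2R,3R)-3,5,7-tris(benzyloxy)-2-[3,4-bis(benzyloxy)phenyl]-8-bromochroman F4. Exchange the bromide with n-BuLi (THF, −78 °C), transmetalate with CeCl3 to suppress enolisation, and add the aryl nucleophile to 4 to give the tertiary carbinol (2S)-7-(benzyloxy)-2-[4-(benzyloxy)phenyl]-4-[penta-O-benzylepicatechin-8-yl]chroman-4-ol F5. Ionic hydrogenation (Et3SiH, CF3CO2H, CH2Cl2, −40 → 0 °C) then delivers hydride to the C4 cation anti to the 2-aryl group, as NaBH4 does with flavanones, so the bulky aryl group is left cis to the 2-aryl group, giving the hepta-O-benzyl ether of the target F6 with C8 regiochemistry fixed by the bromide. H2 with Pd(OH)2/C (THF/MeOH/H2O, rt) finally gives 9.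

Step 4. The oxidation-sensitive polyphenolic dimer may debenzylate incompletely or be over-reduced. The fallback sets out from 5 and comes back at 9; it unmasks before coupling. Hydrogenolyse 5 (H2, Pd/C, EtOAc/EtOH, trace Et3N to protect the C4–OH) to (2S,4S)-2-(4-hydroxyphenyl)chroman-4,7-diol F7. Condense F7 with 6 (5 equiv) in 0.1 M aqueous HCl/EtOH at rt, where the free 7-OH lets the electrophile form as a neutral ring A para-quinone methide. 9 is then separated directly from its 4β epimer and the C6-linked isomers.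

**Further compounds**
F1 | step 2 | (E)-1-[4-(benzyloxy)-2-hydroxyphenyl]-3-(dimethylamino)prop-2-en-1-one | CN(C)/C=C/C(=O)c1ccc(OCc2ccccc2)cc1O
F2 | step 2 | 7-(benzyloxy)-4H-chromen-4-one | O=c1ccoc2cc(OCc3ccccc3)ccc12
F3 | step 3 | (2R,3R)-3,5,7-tris(benzyloxy)-2-[3,4-bis(benzyloxy)phenyl]chroman | c3ccccc3CO[C@@H]1Cc2c(OCc3ccccc3)cc(OCc3ccccc3)cc2O[C@@H]1c1ccc(OCc3ccccc3)c(OCc3ccccc3)c1
F4 | step 3 | (2R,3R)-3,5,7-tris(benzyloxy)-2-[3,4-bis(benzyloxy)phenyl]-8-bromochroman | c3ccccc3CO[C@@H]1Cc2c(OCc3ccccc3)cc(OCc3ccccc3)c(Br)c2O[C@@H]1c1ccc(OCc3ccccc3)c(OCc3ccccc3)c1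
F5 | step 3 | (2S)-7-(benzyloxy)-2-[4-(benzyloxy)phenyl]-4-[penta-O-benzylepicatechin-8-yl]chroman-4-ol (C4 configuration not assigned, removed in the next operation) | O(Cc5ccccc5)c1ccc([C@@H]2CC(O)(c3c(OCc5ccccc5)cc(OCc5ccccc5)c4c3O[C@H](c3ccc(OCc5ccccc5)c(OCc5ccccc5)c3)[C@H](OCc3ccccc3)C4)c3ccc(OCc5ccccc5)cc3O2)cc1
F6 | step 3 | hepta-O-benzyl ether of the target, (2R,3R)-3,5,7-tris(benzyloxy)-2-[3,4-bis(benzyloxy)phenyl]-8-{(2S,4S)-7-(benzyloxy)-2-[4-(benzyloxy)phenyl]chroman-4-yl}chroman | O(Cc5ccccc5)c1ccc([C@@H]2C[C@H](c3c(OCc5ccccc5)cc(OCc5ccccc5)c4c3O[C@H](c3ccc(OCc5ccccc5)c(OCc5ccccc5)c3)[C@H](OCc3ccccc3)C4)c3ccc(OCc5ccccc5)cc3O2)cc1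
F7 | step 4 | (2S,4S)-2-(4-hydroxyphenyl)chroman-4,7-diol | Oc1ccc([C@@H]2C[C@H](O)c3ccc(O)cc3O2)cc1
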